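**Retrosynthetic overview** (C1–C20 = acid-chain numbering, C1 = ester carbon; the oxolane carbons are C5 and C8)
1. Last bond: the enyne C10–C11 by Sonogashira coupling of oxolane alkyne 12 with bromo-iodo-triene 24.
2. The oxolane, the only ring of the target, is closed through the C8–O bond by a copper-catalysed propargylic cycloetherification of hydroxy carbonate 11, which sets C8.
3. 11 comes from δ-lactone 10; the lactone masks the C5 hydroxyl and is the latent methyl ester. It is built from pent-4-enal and the zinc reagent of methyl 4-iodobutanoate (asymmetric addition sets C5), then ozonolysis and ethynyl addition.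
4. 24 comes from a Z-selective Wittig reaction (phosphonium 18 + silyl propynal) between two hydrozirconation/halogenation steps; the C7 chain is from 1,5-dibromopentane and acetylide.
5. Ring order: δ-lactone (formed in step 1, opened in step 4), then oxolane (step 4).

Assumption: the sense of induction of the two chiral ligands (steps 1 and 4) is assigned by analogy with their usual models; if either proves opposite, the enantiomeric ligand is used.

**Step 1**
Reactants: 1 methyl 4-iodobutanoate; 2 pent-4-enal
Product: 5 (6R)-6-(but-3-en-1-yl)oxan-2-one, via diorganozinc 3 (not isolated), via hydroxy ester 4 (not isolated)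
Conditions: 1, Et2Zn, CuI (cat.), neat, 50 °C, then vacuum; Ti(OiPr)4, (1S,2S)-1,2-bis(trifluoromethanesulfonamido)cyclohexane (8 mol %), toluene, −20 °C, then 2; 1 M HCl; TsOH (cat.), toluene, 60 °C
Reagents that add atoms: none
Why: Catalytic asymmetric addition of a functionalised dialkylzinc to an aldehyde (Ti–bis-sulfonamide, Knochel/Ohno type) delivers the ester-bearing alkyl group to the Re face of 2 and sets C5 as R, and acid-catalysed lactonisation of the δ-hydroxy ester then masks that hydroxyl.

**Step 2**
Reactants: 5 (6R)-6-(but-3-en-1-yl)oxan-2-one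
Product: 7 3-[(2R)-6-oxooxan-2-yl]propanal, via ozonide 6 (not isolated)
Conditions: O3, CH2Cl2, −78 °C; then PPh3, −78 °C → rt
Reagents that add atoms: ozone, [O-][O+]=O
Why: Ozonolysis with reductive work-up cleaves only the terminal alkene; the lactone and the stereocenter are untouched.

**Step 3**
Reactants: 7 3-[(2R)-6-oxooxan-2-yl]propanal; 8 ethynylmagnesium bromide
Product: 10 tert-butyl (3RS)-5-[(2R)-6-oxooxan-2-yl]pent-1-yn-3-yl carbonate, via magnesium alkoxide 9 (not isolated)
Conditions: HC≡CMgBr (1.2 equiv), THF, −78 °C; then Boc2O, −78 → 0 °C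
Reagents that add atoms: di-tert-butyl dicarbonate, CC(C)(C)OC(=O)OC(=O)OC(C)(C)C
Why: Grignard 1,2-addition is much faster at the aldehyde than at the δ-lactone at −78 °C, and in-situ acylation of the alkoxide gives the propargylic carbonate; the new carbinol centre is left as a 1:1 mixture because step 4 erases it.

**Step 4**
Reactants: 10 tert-butyl (3RS)-5-[(2R)-6-oxooxan-2-yl]pent-1-yn-3-yl carbonate
Product: 12 methyl 4-[(2R,5S)-5-ethynyloxolan-2-yl]butanoate, via open-chain hydroxy ester 11 (not isolated)
Conditions: NaOMe (0.1 equiv), MeOH, 0 °C; AcOH (0.1 equiv), evaporate below 20 °C; then Cu(MeCN)4PF6 (5 mol %), (S,S)-Ph-pybox (6 mol %), i-Pr2NEt (0.2 equiv), t-AmOH, −10 °C → rt, argon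
Reagents that add atoms: methanol, CO
Why: Proposed new method: a copper-catalysed, stereoconvergent propargylic cycloetherification in which methanolysis first frees the (5R)-hydroxyl and the methyl ester, Cu(I)/pybox then forms the copper acetylide, loss of tert-butyl carbonate (giving CO2 and t-BuO− as internal base) gives a planar copper allenylidene that erases the propargylic centre of both epimers, and 5-exo attack of the tethered secondary alcohol on the γ-carbon from the face left open by the ligand closes the oxolane and sets C8 as S (2,5-trans) under catalyst control; the closest known reaction type is the Cu–pybox enantioselective propargylic etherification and amination of propargylic esters via copper allenylidenes (Nishibayashi-type propargylic substitution), which has not been shown for a diastereoconvergent ring closure by an aliphatic secondary alcohol at an alkyl-substituted propargylic carbon.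

**Step 5**
Reactants: 13 1,5-dibromopentane; 14 lithium acetylide–ethylenediamine complex
Product: 15 7-bromohept-1-yne
Conditions: 13 (3 equiv), DMSO, 0 °C → rt
Reagents that add atoms: none
Why: SN2 alkylation of an acetylide; the excess of the cheap dibromide suppresses double alkylation and is recovered by distillation.

**Step 6**
Reactants: 15 7-bromohept-1-yne
Product: 17 (1E)-7-bromo-1-iodohept-1-ene, via alkenylzirconocene 16 (not isolated)
Conditions: Cp2Zr(H)Cl, THF, rt; then I2, 0 °C
Reagents that add atoms: iodine, II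
Why: Schwartz hydrozirconation adds Zr–H syn and anti-Markovnikov to the terminal alkyne, and iodinolysis of the C–Zr bond with retention gives only the E-iodoalkene; the primary bromide is inert.

**Step 7**
Reactants: 17 (1E)-7-bromo-1-iodohept-1-ene
Product: 18 [(6E)-7-iodohept-6-en-1-yl]triphenylphosphonium bromide
Conditions: PPh3, MeCN, 80 °C, dark
Reagents that add atoms: triphenylphosphine, c1ccc(cc1)P(c1ccccc1)c1ccccc1
Why: SN2 quaternisation occurs only at the primary bromide, since an sp2 C–I bond does not react with PPh3 without a metal.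

**Step 8**
Reactants: 18 [(6E)-7-iodohept-6-en-1-yl]triphenylphosphonium bromide; 19 3-(trimethylsilyl)prop-2-ynal
Product: 22 (3Z,9E)-10-iododeca-3,9-dien-1-yne, via ylide 20 (not isolated), via silyl enyne 21 (not isolated)
Conditions: NaHMDS (1.0 equiv), THF, −78 °C; 19, −78 °C → rt; then K2CO3, MeOH, rt
Reagents that add atoms: none
Why: Salt-free Wittig olefination of a non-stabilised ylide with an ynal is kinetically cis-selective and sets the 3Z alkene, and K2CO3/MeOH then removes the C-silyl group in the same pot.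

**Step 9**
Reactants: 22 (3Z,9E)-10-iododeca-3,9-dien-1-yne
Product: 24 (1E,3Z,9E)-1-bromo-10-iododeca-1,3,9-triene, via dienylzirconocene 23 (not isolated)
Conditions: Cp2Zr(H)Cl, THF, rt, dark; then NBS, 0 °C
Reagents that add atoms: N-bromosuccinimide, BrN1C(=O)CCC1=O
Why: Schwartz hydrozirconation/bromination: syn addition of Zr–H to the terminal alkyne of the Z-enyne and bromodezirconation with retention give the 1E-bromide without touching the 3Z alkene or the iodoalkene.

**Step 10**
Reactants: 12 methyl 4-[(2R,5S)-5-ethynyloxolan-2-yl]butanoate; 24 (1E,3Z,9E)-1-bromo-10-iododeca-1,3,9-triene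
Product: 25 methyl 4-[(2R,5S)-5-[(3E,9Z,11E)-12-bromododeca-3,9,11-trien-1-yn-1-yl]oxolan-2-yl]butanoate
Conditions: Pd(PPh3)4 (5 mol %), CuI (10 mol %), Et3N, THF, 0 °C → rt, dark; 24 (1.2 equiv), 12 limiting
Reagents that add atoms: none
Why: Sonogashira coupling: Pd(0) inserts into the C(sp2)–I bond much faster than into the dienyl C–Br bond at or below room temperature, so with the alkyne limiting the E-enyne forms with retention while the bromodiene and both ring stereocenters are preserved.

**Compound list**
1 | methyl 4-iodobutanoate | COC(=O)CCCI | starting material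
2 | pent-4-enal | C=CCCC=O | starting material
3 | bis(4-methoxy-4-oxobutyl)zinc | COC(=O)CCC[Zn]CCCC(=O)OC | intermediate
4 | methyl (5R)-5-hydroxynon-8-enoate | COC(=O)CCC[C@@H](O)CCC=C | intermediate
5 | (6R)-6-(but-3-en-1-yl)oxan-2-one | C=CCC[C@H]1CCCC(=O)O1 | intermediate
6 | (6R)-6-[2-(1,2,4-trioxolan-3-yl)ethyl]oxan-2-one | O=C1CCC[C@H](CCC2OCOO2)O1 | intermediate
7 | 3-[(2R)-6-oxooxan-2-yl]propanal | O=CCC[C@H]1CCCC(=O)O1 | intermediate
8 | ethynylmagnesium bromide | C#C[Mg]Br | starting material
9 | bromomagnesium (3RS)-5-[(2R)-6-oxooxan-2-yl]pent-1-yn-3-olate | C#CC(O[Mg]Br)CC[C@H]1CCCC(=O)O1 | intermediate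
10 | tert-butyl (3RS)-5-[(2R)-6-oxooxan-2-yl]pent-1-yn-3-yl carbonate | C#CC(OC(=O)OC(C)(C)C)CC[C@H]1CCCC(=O)O1 | intermediate
11 | methyl (5R,8RS)-8-[(tert-butoxycarbonyl)oxy]-5-hydroxydec-9-ynoate | COC(=O)CCC[C@@H](O)CCC(OC(=O)OC(C)(C)C)C#C | intermediate
12 | methyl 4-[(2R,5S)-5-ethynyloxolan-2-yl]butanoate | COC(=O)CCC[C@@H]1CC[C@@H](C#C)O1 | intermediate
13 | 1,5-dibromopentane | BrCCCCCBr | starting material
14 | lithium acetylide–ethylenediamine complex | [Li]C#C.NCCN | starting material
15 | 7-bromohept-1-yne | C#CCCCCCBr | intermediate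
16 | [(1E)-7-bromohept-1-en-1-yl](chlorido)bis(cyclopentadienyl)zirconium | BrCCCCC/C=C/[Zr](Cl)(C1C=CC=C1)C1C=CC=C1 | intermediate
17 | (1E)-7-bromo-1-iodohept-1-ene | BrCCCCC/C=C/I | intermediate
18 | [(6E)-7-iodohept-6-en-1-yl]triphenylphosphonium bromide | I/C=C/CCCCC[P+](c1ccccc1)(c1ccccc1)c1ccccc1.[Br-] | intermediate
19 | 3-(trimethylsilyl)prop-2-ynal | C[Si](C)(C)C#CC=O | starting material
20 | [(6E)-7-iodohept-6-en-1-ylidene]triphenylphosphorane | I/C=C/CCCCC=P(c1ccccc1)(c1ccccc1)c1ccccc1 | intermediate
21 | [(3Z,9E)-10-iododeca-3,9-dien-1-yn-1-yl]trimethylsilane | C[Si](C)(C)C#C/C=C\CCCC/C=C/I | intermediate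
22 | (3Z,9E)-10-iododeca-3,9-dien-1-yne | C#C/C=C\CCCC/C=C/I | intermediate
23 | [(1E,3Z,9E)-10-iododeca-1,3,9-trien-1-yl](chlorido)bis(cyclopentadienyl)zirconium | Cl[Zr](/C=C/C=C\CCCC/C=C/I)(C1C=CC=C1)C1C=CC=C1 | intermediate
24 | (1E,3Z,9E)-1-bromo-10-iododeca-1,3,9-triene | Br/C=C/C=C\CCCC/C=C/I | intermediate
25 | methyl 4-[(2R,5S)-5-[(3E,9Z,11E)-12-bromododeca-3,9,11-trien-1-yn-1-yl]oxolan-2-yl]butanoate | COC(=O)CCC[C@@H]1CC[C@@H](C#C/C=C/CCCC/C=C\C=C\Br)O1 | target

**Totals**
Total step count: 10. Longest linear sequence: 6 steps (13 → 15 → 17 → 18 → 22 → 24 → 25); the other arm is 5 steps (1 + 2 → 5 → 7 → 10 → 12 → 25).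

**Three steps most likely to fail**

Step 4 (the proposed new cyclisation). The risks are β-elimination of the copper allenylidene to a 1,3-enyne, weak catalyst control of the 2,5-trans/cis ratio, and re-lactonisation of 11. The fallback uses known chemistry and sets out from 4, which is isolated after the HCl quench of step 1 instead of being lactonised. Mukaiyama aerobic oxidative cyclisation of this 4-pentenol-type alcohol (Co(modp)2 10 mol %, O2 1 atm, t-BuOOH, i-PrOH, 55 °C) forms the C8–O bond and gives methyl 4-[(2R,5S)-5-(hydroxymethyl)oxolan-2-yl]butanoate F1, with the 2,5-trans selectivity (typically ≥ 95:5) that this reaction is known for. Dess–Martin oxidation (NaHCO3, CH2Cl2) gives methyl 4-[(2R,5S)-5-formyloxolan-2-yl]butanoate F2. Ohira–Bestmann alkynylation (dimethyl (1-diazo-2-oxopropyl)phosphonate, K2CO3, MeOH, 0 °C) then gives 12, where the fallback comes back to the route.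

Step 9 (hydrozirconation/bromination of the Z-enyne next to an iodoalkene). The risks are loss of the 3Z geometry, reduction of the C–I bond and a light- and acid-sensitive product. The fallback sets out from 18 and installs the bromodiene in one olefination instead. Ylide 20 (NaHMDS, THF, −78 °C) is treated with (2E)-3-bromoprop-2-enal F5, which gives 24 directly (Z at the new alkene, the E-bromoalkene carried in), where it comes back to the route. The aldehyde is made from propiolic acid: 48 % HBr at 95 °C gives (2E)-3-bromoprop-2-enoic acid F3, BH3·SMe2 gives (2E)-3-bromoprop-2-en-1-ol F4, and MnO2 in CH2Cl2 gives F5, used at once as a solution.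

Step 10 (iodide versus bromide selectivity in the Sonogashira coupling). The risk is competing coupling at the dienyl bromide and oligomer formation. The fallback sets out from 12 and 21 (isolated before the desilylation of step 8), so that no C–Br bond is present during the palladium step. Sonogashira coupling gives methyl 4-[(2R,5S)-5-[(3E,9Z)-12-(trimethylsilyl)dodeca-3,9-diene-1,11-diyn-1-yl]oxolan-2-yl]butanoate F6. K2CO3/MeOH gives the terminal enyne methyl 4-[(2R,5S)-5-[(3E,9Z)-dodeca-3,9-diene-1,11-diyn-1-yl]oxolan-2-yl]butanoate F7. Cp2Zr(H)Cl (1.1 equiv, THF, 0 °C) reacts at the terminal alkyne to give the dienylzirconocene methyl 4-[(2R,5S)-5-[(3E,9Z,11E)-12-[chloridobis(cyclopentadienyl)zirconio]dodeca-3,9,11-trien-1-yn-1-yl]oxolan-2-yl]butanoate F8, and NBS then gives 25, where it comes back to the route.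

**Further compounds**
F1 | step 4 | methyl 4-[(2R,5S)-5-(hydroxymethyl)oxolan-2-yl]butanoate | COC(=O)CCC[C@@H]1CC[C@@H](CO)O1
F2 | step 4 | methyl 4-[(2R,5S)-5-formyloxolan-2-yl]butanoate | COC(=O)CCC[C@@H]1CC[C@@H](C=O)O1
F3 | step 9 | (2E)-3-bromoprop-2-enoic acid | OC(=O)/C=C/Br
F4 | step 9 | (2E)-3-bromoprop-2-en-1-ol | OC/C=C/Br
F5 | step 9 | (2E)-3-bromoprop-2-enal | O=C/C=C/Br
F6 | step 10 | methyl 4-[(2R,5S)-5-[(3E,9Z)-12-(trimethylsilyl)dodeca-3,9-diene-1,11-diyn-1-yl]oxolan-2-yl]butanoate | COC(=O)CCC[C@@H]1CC[C@@H](C#C/C=C/CCCC/C=C\C#C[Si](C)(C)C)O1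
F7 | step 10 | methyl 4-[(2R,5S)-5-[(3E,9Z)-dodeca-3,9-diene-1,11-diyn-1-yl]oxolan-2-yl]butanoate | COC(=O)CCC[C@@H]1CC[C@@H](C#C/C=C/CCCC/C=C\C#C)O1
F8 | step 10 | methyl 4-[(2R,5S)-5-[(3E,9Z,11E)-12-[chloridobis(cyclopentadienyl)zirconio]dodeca-3,9,11-trien-1-yn-1-yl]oxolan-2-yl]butanoate | COC(=O)CCC[C@@H]1CC[C@@H](C#C/C=C/CCCC/C=C\C=C\[Zr](Cl)(C2C=CC=C2)C2C=CC=C2)O1
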